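**A direct plan would** make both diaryl ethers by SNAr on formyl-activated aryl fluorides, join rings B and C through an alkyne, and close the 18-membered ring by McMurry coupling of the dialdehyde A1 at the ring A–ring D bridge.
Hydrogenation would then give the trimethyl ether A2, BBr3 the hydroquinone A3, and a mild oxidant the quinone.
Its weakest steps would be:
- the reductive carbonyl coupling that closes the ring: nothing in A1 favours the intramolecular pathway, so closure would rest on dilution alone, with pinacols and oligomers as likely companions;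
- the threefold BBr3 ether cleavage of A2: the harshest reagent of the plan would meet the most precious intermediate and leave the air-sensitive A3, to be used crude;
- the three steps after ring closure (alkene hydrogenation, demethylation, oxidation): they add no skeletal bond, and the last must tell a hydroquinone from a free phenol.

**Plan of the new route**
The retrosynthesis cuts the quinone C2–O bond to ring C first (the ring-closing bond), then the benzylic C=C bonds of both two-carbon bridges (two Wittig reactions, one hydrogenation) and the A–O–B ether (SNAr).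
The four six-membered rings are bought; ring D becomes the quinone before the macrocycle exists, and the 18-membered ring arises last, directly as the natural product.
Feature used: in the 2-aryloxy-3-alkyl-1,4-benzoquinone, C2 is the β-carbon of the C4 enone; with Cl in place of the aryloxy group it is a vinylogous acid chloride.
Oxidation thus turns the nucleophilic ring D into the electrophile onto which the ring-C phenoxide closes (polarity reversal by oxidation).
No carbonyl coupling, Lewis-acid ether cleavage or redox adjustment follows ring closure: the benzyl groups fall in the hydrogenation, the silyl groups in the ring-closing step itself.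

Key step: step 10

Assumption: the target SMILES has no stereocentre and the 18-membered ring is taken as conformationally mobile, so the compound is achiral and the constitution drawn is the single species to be made.

**Route**

Step 1
Reactants: 1 2-chloro-1,4-dimethoxybenzene
Product: 4 (2-chloro-3,6-dimethoxyphenyl)methanol, via (2-chloro-3,6-dimethoxyphenyl)lithium 2 (not isolated), via 2-chloro-3,6-dimethoxybenzaldehyde 3 (not isolated)
Conditions: n-BuLi, THF, −78 °C; DMF, −78 → 0 °C; then MeOH, NaBH4, 0 °C
Reagents that add atoms: N,N-dimethylformamide, CN(C)C=O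
Why: Directed ortho-metalation at the C–H flanked by Cl and OMe (the most acidic site; −78 °C keeps the ortho-chloro aryllithium from collapsing to the aryne), formylation with DMF and in-flask borohydride reduction should give the benzylic alcohol in one operation.

Step 2
Reactants: 4 (2-chloro-3,6-dimethoxyphenyl)methanol
Product: 5 (2-chloro-3,6-dimethoxybenzyl)triphenylphosphonium bromide
Conditions: PPh3·HBr, MeCN, reflux
Reagents that add atoms: triphenylphosphine hydrobromide, [Br-].c1ccc([PH+](c2ccccc2)c2ccccc2)cc1
Why: Electron-rich benzylic alcohols are converted directly into benzylphosphonium bromides by PPh3·HBr (ionisation to the benzylic bromide, then SN2 quaternisation of the phosphine).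

Step 3
Reactants: 6 3-(benzyloxy)benzyl bromide
Product: 7 [3-(benzyloxy)benzyl]triphenylphosphonium bromide
Conditions: PPh3, toluene, reflux
Reagents that add atoms: triphenylphosphine, c1ccc(cc1)P(c1ccccc1)c1ccccc1
Why: SN2 quaternisation of triphenylphosphine by a primary benzylic bromide.

Step 4
Reactants: 7 [3-(benzyloxy)benzyl]triphenylphosphonium bromide; 8 4-(benzyloxy)-3-hydroxybenzaldehyde
Product: 10 2-(benzyloxy)-5-{2-[3-(benzyloxy)phenyl]ethenyl}phenol (E/Z mixture), via [3-(benzyloxy)benzylidene]triphenylphosphorane 9 (not isolated)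
Conditions: KOtBu (2.2 equiv), THF, 0 °C → rt; dil. HCl
Reagents that add atoms: none
Why: Wittig olefination with a semi-stabilised benzylic ylide; the phenol, meta to the formyl group, is carried as its phenoxide by the extra equivalent of base without deactivating the aldehyde, and the alkene geometry is irrelevant because it is hydrogenated in step 7.

Step 5
Reactants: 10 2-(benzyloxy)-5-{2-[3-(benzyloxy)phenyl]ethenyl}phenol; 11 4-fluorobenzaldehyde
Product: 12 4-(2-(benzyloxy)-5-{2-[3-(benzyloxy)phenyl]ethenyl}phenoxy)benzaldehyde (E/Z mixture)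
Conditions: K2CO3, DMF, 120 °C
Reagents that add atoms: none
Why: SNAr of the phenoxide on the para-formyl-activated aryl fluoride forms the A–O–B diaryl ether; the formyl group is the future benzylic carbon of the A–D bridge, and benzyl ethers and the stilbene are inert to carbonate.

Step 6
Reactants: 12 4-(2-(benzyloxy)-5-{2-[3-(benzyloxy)phenyl]ethenyl}phenoxy)benzaldehyde; 5 (2-chloro-3,6-dimethoxybenzyl)triphenylphosphonium bromide
Product: 14 2-chloro-3-{2-[4-(2-(benzyloxy)-5-{2-[3-(benzyloxy)phenyl]ethenyl}phenoxy)phenyl]ethenyl}-1,4-dimethoxybenzene (mixture of alkene isomers), via (2-chloro-3,6-dimethoxybenzylidene)triphenylphosphorane 13 (not isolated)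
Conditions: KOtBu, THF, 0 °C → rt
Reagents that add atoms: none
Why: A second Wittig olefination joins ring D, already carrying the C2 chlorine, to ring A; the aldehyde is non-enolisable and the aryl chloride and benzyl ethers do not react with the ylide.

Step 7
Reactants: 14 2-chloro-3-{2-[4-(2-(benzyloxy)-5-{2-[3-(benzyloxy)phenyl]ethenyl}phenoxy)phenyl]ethenyl}-1,4-dimethoxybenzene
Product: 15 2-{4-[2-(2-chloro-3,6-dimethoxyphenyl)ethyl]phenoxy}-4-[2-(3-hydroxyphenyl)ethyl]phenol
Conditions: H2 (1 atm), 10% Pd/C, EtOAc–AcOH (20:1), rt, stopped after uptake of 4 equiv H2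
Reagents that add atoms: none
Why: Catalytic hydrogenation should saturate both stilbenes and hydrogenolyse both benzyl ethers in one operation, while the electron-rich, doubly ortho-substituted aryl chloride is the slowest site on Pd in base-free medium and the methyl ethers are inert.

Step 8
Reactants: 15 2-{4-[2-(2-chloro-3,6-dimethoxyphenyl)ethyl]phenoxy}-4-[2-(3-hydroxyphenyl)ethyl]phenol
Product: 16 bis(triisopropylsilyl) ether of 15 (both phenols silylated)
Conditions: TIPSCl, imidazole, DMF, 40 °C
Reagents that add atoms: triisopropylsilyl chloride, CC(C)[Si](Cl)(C(C)C)C(C)C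
Why: Standard silylation of phenols; TIPS is chosen because aryl TIPS ethers withstand the acidic aqueous oxidant of step 9 yet fall to fluoride at room temperature.

Step 9
Reactants: 16 bis(triisopropylsilyl) ether of 15
Product: 17 2-chloro-3-{2-[4-(2-[(triisopropylsilyl)oxy]-5-{2-[3-((triisopropylsilyl)oxy)phenyl]ethyl}phenoxy)phenyl]ethyl}-1,4-benzoquinone
Conditions: CAN (2.5 equiv), MeCN/THF/H2O, 0 °C
Reagents that add atoms: water, O
Why: CAN oxidative demethylation of the 1,4-dimethoxyarene (radical cation, attack of water, loss of two MeOH) gives the p-benzoquinone; ring D is the only para-dioxygenated and hence most easily oxidised ring, and the silyl caps keep rings B and C from oxidation or nitration.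

Step 10
Reactants: 17 2-chloro-3-{2-[4-(2-[(triisopropylsilyl)oxy]-5-{2-[3-((triisopropylsilyl)oxy)phenyl]ethyl}phenoxy)phenyl]ethyl}-1,4-benzoquinone
Product: 19 marchantinquinone, via the dicesium bis(phenoxide) of the desilylated seco-chloroquinone 18 (not isolated)
Conditions: CsF (6 equiv), DMF, rt, Ar, 17 added over 10 h (final 1 mM); dil. HCl
Reagents that add atoms: none
Why: Fluoride cleaves both aryl O–Si bonds, the ring-C phenoxide adds to C2 of the chloroquinone (the Cl-bearing β-carbon of the C4 enone, a vinylogous acid chloride) and the resulting enolate expels chloride, i.e. addition–elimination on a quinone made electrophilic by oxidation of the formerly nucleophilic ring D. The closest known reaction type is the displacement of halide from 2-halo-1,4-quinones by phenoxides under mild base, combined with the fluoride-triggered use of aryl silyl ethers as latent phenoxides in macrocyclic diaryl-ether closures. The 18-membered ring is closed in 18-endo-trig fashion (the attacked C2=C3 bond lies inside the new ring) and no stereocentre is formed. Site selectivity for C2 over C5/C6 rests on the chloride: only the C2 adduct can collapse irreversibly, whereas oxa-Michael adducts at the C–H positions revert. Selectivity between the two phenoxides rests on ring size: the ring-B phenoxide could reach C2 only through a strained 12-membered ring spanning the para-phenylene ring A, so it is simply reprotonated on work-up. Ring closure should be favoured over oligomerisation by the low stationary concentration and the four rigid arene panels of the chain, and the product needs no further step.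

**Compound list**

1 | 2-chloro-1,4-dimethoxybenzene | COc1ccc(OC)c(Cl)c1 | starting material
2 | (2-chloro-3,6-dimethoxyphenyl)lithium | COc1ccc(OC)c([Li])c1Cl | intermediate (not isolated)
3 | 2-chloro-3,6-dimethoxybenzaldehyde | COc1ccc(OC)c(C=O)c1Cl | intermediate (not isolated)
4 | (2-chloro-3,6-dimethoxyphenyl)methanol | COc1ccc(OC)c(CO)c1Cl | intermediate
5 | (2-chloro-3,6-dimethoxybenzyl)triphenylphosphonium bromide | COc1ccc(OC)c(C[P+](c2ccccc2)(c2ccccc2)c2ccccc2)c1Cl.[Br-] | intermediate
6 | 3-(benzyloxy)benzyl bromide | BrCc1cccc(OCc2ccccc2)c1 | starting material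
7 | [3-(benzyloxy)benzyl]triphenylphosphonium bromide | [Br-].c1ccc(COc2cccc(C[P+](c3ccccc3)(c3ccccc3)c3ccccc3)c2)cc1 | intermediate
8 | 4-(benzyloxy)-3-hydroxybenzaldehyde | O=Cc1ccc(OCc2ccccc2)c(O)c1 | starting material
9 | [3-(benzyloxy)benzylidene]triphenylphosphorane | c1ccc(COc2cccc(C=P(c3ccccc3)(c3ccccc3)c3ccccc3)c2)cc1 | intermediate (not isolated)
10 | 2-(benzyloxy)-5-{2-[3-(benzyloxy)phenyl]ethenyl}phenol (E/Z mixture) | Oc1cc(C=Cc2cccc(OCc3ccccc3)c2)ccc1OCc1ccccc1 | intermediate
11 | 4-fluorobenzaldehyde | O=Cc1ccc(F)cc1 | starting material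
12 | 4-(2-(benzyloxy)-5-{2-[3-(benzyloxy)phenyl]ethenyl}phenoxy)benzaldehyde (E/Z mixture) | O=Cc1ccc(Oc2cc(C=Cc3cccc(OCc4ccccc4)c3)ccc2OCc2ccccc2)cc1 | intermediate
13 | (2-chloro-3,6-dimethoxybenzylidene)triphenylphosphorane | COc1ccc(OC)c(C=P(c2ccccc2)(c2ccccc2)c2ccccc2)c1Cl | intermediate (not isolated)
14 | 2-chloro-3-{2-[4-(2-(benzyloxy)-5-{2-[3-(benzyloxy)phenyl]ethenyl}phenoxy)phenyl]ethenyl}-1,4-dimethoxybenzene (alkene isomer mixture) | COc1ccc(OC)c(C=Cc2ccc(Oc3cc(C=Cc4cccc(OCc5ccccc5)c4)ccc3OCc3ccccc3)cc2)c1Cl | intermediate
15 | 2-{4-[2-(2-chloro-3,6-dimethoxyphenyl)ethyl]phenoxy}-4-[2-(3-hydroxyphenyl)ethyl]phenol | COc1ccc(OC)c(CCc2ccc(Oc3cc(CCc4cccc(O)c4)ccc3O)cc2)c1Cl | intermediate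
16 | bis(triisopropylsilyl) ether of 15 | COc1ccc(OC)c(CCc2ccc(Oc3cc(CCc4cccc(O[Si](C(C)C)(C(C)C)C(C)C)c4)ccc3O[Si](C(C)C)(C(C)C)C(C)C)cc2)c1Cl | intermediate
17 | 2-chloro-3-{2-[4-(2-[(triisopropylsilyl)oxy]-5-{2-[3-((triisopropylsilyl)oxy)phenyl]ethyl}phenoxy)phenyl]ethyl}-1,4-benzoquinone | O=C1C=CC(=O)C(Cl)=C1CCc1ccc(Oc2cc(CCc3cccc(O[Si](C(C)C)(C(C)C)C(C)C)c3)ccc2O[Si](C(C)C)(C(C)C)C(C)C)cc1 | intermediate
18 | dicesium bis(phenoxide) of the desilylated seco-chloroquinone | [Cs+].[Cs+].O=C1C=CC(=O)C(Cl)=C1CCc1ccc(Oc2cc(CCc3cccc([O-])c3)ccc2[O-])cc1 | intermediate (not isolated)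
19 | marchantinquinone (achiral) | O=C1C=CC(=O)C2=C1CCc1ccc(cc1)Oc1cc(ccc1O)CCc1cccc(c1)O2 | target

**Summary**

Total steps: 10. Longest linear sequence: 8 steps (steps 3–10, from 3-(benzyloxy)benzyl bromide 6).

Steps most likely to fail:

1. Step 10 (ring closure). What may go wrong: intermolecular substitution leading to oligomers, reaction of the ring-B phenoxide with a second molecule, or base-induced degradation of the quinone before closure. The fallback sets out from 15 and comes back at 19, and leaves only one nucleophile in the ring-closing step. The unhindered ring-C phenol of 15 would be silylated selectively (TIPSCl 1.05 equiv, imidazole, CH2Cl2, 0 °C) to the ring-C mono(triisopropylsilyl) ether F1. The hindered ring-B phenol would be capped with MOMCl/iPr2NEt to give the ring-B methoxymethyl ether F2. CAN as in step 9 would give the chloroquinone F3. CsF in DMF at high dilution would then free a single phenoxide and close the ring to marchantinquinone O-methoxymethyl ether F4. TFA in CH2Cl2 at 0 °C would remove the acetal to give 19.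

2. Step 7 (global hydrogenation). What may go wrong: hydrogenolysis of the aryl C–Cl bond before the hindered alkene and both benzyl ethers have reacted. The fallback sets out from 14 and comes back at 15, and separates reduction from debenzylation without a metal catalyst. Diimide (TsNHNH2, NaOAc, THF/H2O, reflux) would saturate both alkenes without touching C–Cl or O–benzyl bonds and give the saturated dibenzyl ether F5. BCl3 with pentamethylbenzene in CH2Cl2 at −78 °C would then cleave the two benzyl ethers, not the methyl ethers, to give 15.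

3. Step 9 (quinone formation). What may go wrong: one-electron oxidation of rings A or B, acid-induced loss of a silyl group followed by oxidation or nitration of the freed phenol, or oxidative dimerisation at C5/C6. The fallback sets out from 16 and comes back at 17. Anodic oxidation in methanol (Pt anode, LiClO4, constant current, 0 °C) would give the quinone bis(dimethyl ketal) F6 under neutral conditions. Brief hydrolysis with 1 M HCl in THF would then unmask the quinone 17.

**Further compounds**

F1 | step 10 | 2-{4-[2-(2-chloro-3,6-dimethoxyphenyl)ethyl]phenoxy}-4-(2-{3-[(triisopropylsilyl)oxy]phenyl}ethyl)phenol | COc1ccc(OC)c(CCc2ccc(Oc3cc(CCc4cccc(O[Si](C(C)C)(C(C)C)C(C)C)c4)ccc3O)cc2)c1Cl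
F2 | step 10 | ring-B methoxymethyl ether of F1 | COc1ccc(OC)c(CCc2ccc(Oc3cc(CCc4cccc(O[Si](C(C)C)(C(C)C)C(C)C)c4)ccc3OCOC)cc2)c1Cl
F3 | step 10 | 2-chloro-3-{2-[4-(2-(methoxymethoxy)-5-{2-[3-((triisopropylsilyl)oxy)phenyl]ethyl}phenoxy)phenyl]ethyl}-1,4-benzoquinone | O=C1C=CC(=O)C(Cl)=C1CCc1ccc(Oc2cc(CCc3cccc(O[Si](C(C)C)(C(C)C)C(C)C)c3)ccc2OCOC)cc1
F4 | step 10 | marchantinquinone O-methoxymethyl ether (ring B) | O=C1C=CC(=O)C2=C1CCc1ccc(cc1)Oc1cc(ccc1OCOC)CCc1cccc(c1)O2
F5 | step 7 | 2-chloro-3-{2-[4-(2-(benzyloxy)-5-{2-[3-(benzyloxy)phenyl]ethyl}phenoxy)phenyl]ethyl}-1,4-dimethoxybenzene | COc1ccc(OC)c(CCc2ccc(Oc3cc(CCc4cccc(OCc5ccccc5)c4)ccc3OCc3ccccc3)cc2)c1Cl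
F6 | step 9 | quinone bis(dimethyl ketal) of 17 (2-chloro-3,3,6,6-tetramethoxycyclohexa-1,4-diene bearing the bis-silylated side chain at C1) | COC1(OC)C=CC(OC)(OC)C(Cl)=C1CCc1ccc(Oc2cc(CCc3cccc(O[Si](C(C)C)(C(C)C)C(C)C)c3)ccc2O[Si](C(C)C)(C(C)C)C(C)C)cc1
A1 | direct plan | 2-(3-{2-[3-(4-formylphenoxy)-4-methoxyphenyl]ethyl}phenoxy)-3,6-dimethoxybenzaldehyde | COc1ccc(CCc2cccc(Oc3c(C=O)c(OC)ccc3OC)c2)cc1Oc1ccc(C=O)cc1
A2 | direct plan | macrocyclic bis(bibenzyl) trimethyl ether | COc1ccc2cc1Oc1ccc(cc1)CCc1c(OC)ccc(OC)c1Oc1cccc(CC2)c1
A3 | direct plan | macrocyclic hydroquinone triol | Oc1ccc2cc1Oc1ccc(cc1)CCc1c(O)ccc(O)c1Oc1cccc(CC2)c1
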